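Tuesday's flask levels off at 82.1 % of its charge and stays there, but Wednesday's flask, charged far higher, ends at 1.20 %.

common to all: enzyme 0.1 mol%

| flask | starting material | remark | time |
|---|---|---|---|
| Tuesday's | 7.1 mM | run made earlier |  |
| Wednesday's | 88 mM | run made earlier |  |
| gamma | 5.0 mM |  | 40 h |
| theta | 10 mM |  | 40 h |
| beta | 20 mM |  | 40 h |
| eta | 40 mM |  | 40 h |
| epsilon | 80 mM |  | 40 h |

| run | time / h | target / % |
|---|---|---|
| Tuesday's | 1.50 | 73.4 |
| Tuesday's | 3.00 | 80.4 |
| Tuesday's | 6.00 | 82.0 |
| Tuesday's | 10.0 | 82.5 |
| Tuesday's | 20.0 | 81.7 |
| Wednesday's | 1.50 | 3.8 |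
| Wednesday's | 3.00 | 2.5 |
| Wednesday's | 6.00 | 1.9 |
| Wednesday's | 10.0 | 1.2 |
| Wednesday's | 20.0 | 1.2 |

(readings scatter by 0.5 percentage points)

- "hardly changes" means that all values lie within two and a half points (for a concentration: within two and a half percent of the largest)

- [target] at the end for gamma, theta, beta, eta, epsilon, in this order
- how the row runs (falls all the way / hardly changes / rises, then falls / rises all the way / falls, then rises)

My reckoning assumes that the enzyme makes target in proportion to [starting material], with a making time t_make. I also assume that starting material eats target, with an eating time t_eat at the full charge. Tuesday's level stretch fits a loss that ends with the starting material. Both rates carry [starting material], so it cancels from their ratio, a selectivity factor, and the run integrates in closed form. I join that form's two limits in one line: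

t_make / t_eat = [charge] / H

[target]end = [charge]·H / ([charge] + H)

Tuesday's level gives 32.5 mM for H, the ceiling, the [target] at which eating equals making. Tuesday's rise reads as t_make = 0.667 h, so t_eat = 3.05 h in Tuesday's flask, and t_make is shorter than t_eat.

Wednesday's plateau reads as a ceiling of 1.07 mM, lower than Tuesday's. With t_eat shortened to 0.246 h by the charge, t_make in Wednesday's flask comes out in my reckoning at 20.3 h.

With Tuesday's ceiling I expect 4.33 mM for gamma, 7.65 mM for theta and 12.4 mM for beta. The ceiling sinks somewhere between Tuesday's charge and Wednesday's; I take it to hold through beta, so I expect the row to rise, then fall.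

The forecast gives 4.1 mM, 8 mM, 6 mM, 1.5 mM and 1.1 mM, shape rises, then falls, says of its threshold “its position is the main uncertainty”, and stands below my figure at beta.

The flasks give 4.19 mM, 7.81 mM, 12.8 mM, 13.4 mM and 2.68 mM, shape rises, then falls.

    starting material + enzyme → target + enzyme, rate k1*[starting material]*[enzyme]/(1 + ([starting material]/Km1) + ([starting material]/Ksi1)^2) (5.86 mM, 18.1 mM, k = 4.74 × 10⁵ M⁻¹ h⁻¹)
    starting material + target → side product (k = 32.0 M⁻¹ h⁻¹)
    target → over-reaction product (k = 1.86 × 10⁻⁴ h⁻¹)
    2 enzyme → spent catalyst (k = 95700 M⁻¹ h⁻¹)

Read backwards, beta's result gives a ceiling of 35.6 mM, close to Tuesday's, while epsilon's gives 2.77 mM. In epsilon two things act together, the pairing of enzyme into spent catalyst and the [starting material] term below the line of the rate law, each a part of the fall. Without that term epsilon ends at 23.1 mM, and without the pairing at 53.5 mM.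

The readings stem from a simulated flask with made-up constants.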